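## Retrosynthetic overview

1. Target 15 comes from (2S)-flavanone 14 by removal of two MOM ethers; 14 comes from racemic 13 by a kinetic resolution that leaves the 2S ketone untouched.
2. Ring C is the only ring made: it is closed by oxa-Michael addition of the 2'-OH of chalcone 12 onto the enone.
3. Chalcone 12 comes from the key C–C bond formation, an intermolecular Claisen–Schmidt aldol condensation of methyl ketone 10 (ring A) with aldehyde 8 (ring B).
4. Aldehyde 8 comes from 2-bromoisovanillin 1 (dioxolane, MOM ether, Br/Li exchange, copper-mediated geranylation with 4, acetal hydrolysis); ketone 10 comes from mono-MOM protection of 9.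
5. Ring order: rings A and B are bought as arenes, ring C is closed in step 7, and the C2 configuration is fixed in step 8.

Assumption: the SMILES is read as the (2S)-flavanone with an (E)-geranyl chain; 1, 4 and 9 are taken as commercial.

## Route

Step 1
Reactants: 1 2-bromo-3-hydroxy-4-methoxybenzaldehyde (2-bromoisovanillin)
Product: 2 2-bromo-3-(1,3-dioxolan-2-yl)-6-methoxyphenol
Conditions: ethylene glycol, p-TsOH·H2O (cat.), toluene, reflux, Dean–Stark
Reagents that add atoms: ethylene glycol, OCCO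
Why: Acid-catalysed acetalisation with azeotropic removal of water masks the aldehyde as a base-stable dioxolane ahead of the organolithium step, and the phenol is inert here.

Step 2
Reactants: 2 2-bromo-3-(1,3-dioxolan-2-yl)-6-methoxyphenol
Product: 3 2-[2-bromo-4-methoxy-3-(methoxymethoxy)phenyl]-1,3-dioxolane
Conditions: NaH, MOMCl, DMF, 0 °C to rt
Reagents that add atoms: chloromethyl methyl ether (MOMCl), COCCl
Why: Williamson-type O-alkylation of the sodium phenoxide gives an aryl MOM ether that tolerates n-BuLi and the later basic aldol medium, under acid-free conditions that spare the acetal.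

Step 3
Reactants: 3 2-[2-bromo-4-methoxy-3-(methoxymethoxy)phenyl]-1,3-dioxolane; 4 geranyl bromide [(2E)-1-bromo-3,7-dimethylocta-2,6-diene]
Product: 7 2-{2-[(2E)-3,7-dimethylocta-2,6-dien-1-yl]-4-methoxy-3-(methoxymethoxy)phenyl}-1,3-dioxolane, via aryllithium 5 (not isolated), via arylcopper 6 (not isolated)
Conditions: n-BuLi, THF, −78 °C; CuBr·SMe2, −78 to −40 °C; then 4, −78 to 0 °C; aq. NH4Cl/NH3 quench
Reagents that add atoms: none
Why: Br/Li exchange at −78 °C outruns any attack on the acetal or MOM group, and the chelated arylcopper undergoes SN2-type allylic substitution at the primary carbon of 4 with the (E)-alkene retained.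

Step 4
Reactants: 7 2-{2-[(2E)-3,7-dimethylocta-2,6-dien-1-yl]-4-methoxy-3-(methoxymethoxy)phenyl}-1,3-dioxolane
Product: 8 2-[(2E)-3,7-dimethylocta-2,6-dien-1-yl]-4-methoxy-3-(methoxymethoxy)benzaldehyde
Conditions: PPTS (0.2 equiv), acetone/H2O 10:1, 55 °C
Reagents that add atoms: water, O
Why: Mild acid-catalysed acetal hydrolysis frees the electron-rich benzaldehyde much faster than the aryl MOM ether or the trisubstituted alkenes can react.

Step 5
Reactants: 9 1-(2,6-dihydroxy-4-methoxyphenyl)ethan-1-one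
Product: 10 1-[2-hydroxy-4-methoxy-6-(methoxymethoxy)phenyl]ethan-1-one
Conditions: MOMCl (1.2 equiv), K2CO3, acetone, 0 °C to rt
Reagents that add atoms: chloromethyl methyl ether (MOMCl), COCCl
Why: The two phenols of 9 are equivalent, and after the first Williamson O-alkylation the remaining OH is locked in a hydrogen bond to the ketone, so mono-protection is selective.

Step 6
Reactants: 10 1-[2-hydroxy-4-methoxy-6-(methoxymethoxy)phenyl]ethan-1-one; 8 2-[(2E)-3,7-dimethylocta-2,6-dien-1-yl]-4-methoxy-3-(methoxymethoxy)benzaldehyde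
Product: 12 (2E)-3-{2-[(2E)-3,7-dimethylocta-2,6-dien-1-yl]-4-methoxy-3-(methoxymethoxy)phenyl}-1-[2-hydroxy-4-methoxy-6-(methoxymethoxy)phenyl]prop-2-en-1-one, via aldol adduct 11 (not isolated)
Conditions: KOH (50% aq.), EtOH, 0 °C to rt, 36–48 h; cold dilute HCl to pH 6
Reagents that add atoms: none
Why: In this Claisen–Schmidt (crossed aldol) condensation only the methyl ketone can enolise and the aldehyde cannot self-condense, and E1cB dehydration of the aldol drives the equilibrium to the conjugated (E)-chalcone, joining ring A to ring B.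

Step 7
Reactants: 12 (2E)-3-{2-[(2E)-3,7-dimethylocta-2,6-dien-1-yl]-4-methoxy-3-(methoxymethoxy)phenyl}-1-[2-hydroxy-4-methoxy-6-(methoxymethoxy)phenyl]prop-2-en-1-one
Product: 13 racemic 2-{2-[(2E)-3,7-dimethylocta-2,6-dien-1-yl]-4-methoxy-3-(methoxymethoxy)phenyl}-7-methoxy-5-(methoxymethoxy)-2,3-dihydro-4H-chromen-4-one
Conditions: NaOAc, EtOH, reflux, 24 h
Reagents that add atoms: none
Why: Weak-base intramolecular oxa-Michael addition (6-endo-trig) of the 2'-phenoxide closes ring C, the 6'-OMOM group twisting the chalcone so that the flavanone is favoured at equilibrium; C2 is formed racemic here.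

Step 8
Reactants: 13 racemic 2-{2-[(2E)-3,7-dimethylocta-2,6-dien-1-yl]-4-methoxy-3-(methoxymethoxy)phenyl}-7-methoxy-5-(methoxymethoxy)-2,3-dihydro-4H-chromen-4-one
Product: 14 (2S)-2-{2-[(2E)-3,7-dimethylocta-2,6-dien-1-yl]-4-methoxy-3-(methoxymethoxy)phenyl}-7-methoxy-5-(methoxymethoxy)-2,3-dihydro-4H-chromen-4-one
Conditions: Cp*RhCl[(R,R)-TsDPEN] (1 mol%), HCO2H/Et3N 5:2, EtOAc, rt, stopped at ca. 55% conversion (chiral HPLC), chromatography
Reagents that add atoms: none
Why: In this Noyori–Ikariya-type asymmetric transfer hydrogenation run as a kinetic resolution, the (R,R) catalyst reduces the 2R ketone quickly to the cis-(2R,4R)-flavan-4-ol (hydride anti to the equatorial 2-aryl group) and leaves the mismatched 2S ketone in high ee, which secures the C2 stereocentre.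

Step 9
Reactants: 14 (2S)-2-{2-[(2E)-3,7-dimethylocta-2,6-dien-1-yl]-4-methoxy-3-(methoxymethoxy)phenyl}-7-methoxy-5-(methoxymethoxy)-2,3-dihydro-4H-chromen-4-one
Product: 15 (2S)-2-{2-[(2E)-3,7-dimethylocta-2,6-dien-1-yl]-3-hydroxy-4-methoxyphenyl}-5-hydroxy-7-methoxy-2,3-dihydro-4H-chromen-4-one
Conditions: HCl (ca. 1 M, from conc. aq. HCl) in MeOH, 40 °C, 3–4 h; neutral work-up
Reagents that add atoms: none
Why: Acid-catalysed acetal exchange with methanol cleaves both aryl MOM ethers, while C2 is configurationally stable in acid (ring opening needs base) and the geranyl alkenes tolerate dilute HCl at 40 °C.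

## Compound list

1 | 2-bromo-3-hydroxy-4-methoxybenzaldehyde (2-bromoisovanillin) | O=Cc1ccc(OC)c(O)c1Br | starting material
2 | 2-bromo-3-(1,3-dioxolan-2-yl)-6-methoxyphenol | COc1ccc(C2OCCO2)c(Br)c1O | intermediate
3 | 2-[2-bromo-4-methoxy-3-(methoxymethoxy)phenyl]-1,3-dioxolane | COCOc1c(OC)ccc(C2OCCO2)c1Br | intermediate
4 | geranyl bromide, (2E)-1-bromo-3,7-dimethylocta-2,6-diene | CC(C)=CCC/C(C)=C/CBr | starting material
5 | [6-(1,3-dioxolan-2-yl)-3-methoxy-2-(methoxymethoxy)phenyl]lithium (aryllithium, formed in the flask) | [Li]c1c(C2OCCO2)ccc(OC)c1OCOC | intermediate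
6 | [6-(1,3-dioxolan-2-yl)-3-methoxy-2-(methoxymethoxy)phenyl]copper (arylcopper, formed in the flask) | [Cu]c1c(C2OCCO2)ccc(OC)c1OCOC | intermediate
7 | 2-{2-[(2E)-3,7-dimethylocta-2,6-dien-1-yl]-4-methoxy-3-(methoxymethoxy)phenyl}-1,3-dioxolane | COCOc1c(OC)ccc(C2OCCO2)c1C/C=C(\C)CCC=C(C)C | intermediate
8 | 2-[(2E)-3,7-dimethylocta-2,6-dien-1-yl]-4-methoxy-3-(methoxymethoxy)benzaldehyde | COCOc1c(OC)ccc(C=O)c1C/C=C(\C)CCC=C(C)C | intermediate
9 | 1-(2,6-dihydroxy-4-methoxyphenyl)ethan-1-one | CC(=O)c1c(O)cc(OC)cc1O | starting material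
10 | 1-[2-hydroxy-4-methoxy-6-(methoxymethoxy)phenyl]ethan-1-one | CC(=O)c1c(O)cc(OC)cc1OCOC | intermediate
11 | racemic 3-{2-[(2E)-3,7-dimethylocta-2,6-dien-1-yl]-4-methoxy-3-(methoxymethoxy)phenyl}-3-hydroxy-1-[2-hydroxy-4-methoxy-6-(methoxymethoxy)phenyl]propan-1-one (aldol adduct, formed in the flask) | COCOc1cc(OC)cc(O)c1C(=O)CC(O)c1ccc(OC)c(OCOC)c1C/C=C(\C)CCC=C(C)C | intermediate
12 | (2E)-3-{2-[(2E)-3,7-dimethylocta-2,6-dien-1-yl]-4-methoxy-3-(methoxymethoxy)phenyl}-1-[2-hydroxy-4-methoxy-6-(methoxymethoxy)phenyl]prop-2-en-1-one | COCOc1cc(OC)cc(O)c1C(=O)/C=C/c1ccc(OC)c(OCOC)c1C/C=C(\C)CCC=C(C)C | intermediate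
13 | racemic 2-{2-[(2E)-3,7-dimethylocta-2,6-dien-1-yl]-4-methoxy-3-(methoxymethoxy)phenyl}-7-methoxy-5-(methoxymethoxy)-2,3-dihydro-4H-chromen-4-one | COc1cc(OCOC)c2c(c1)OC(c1ccc(OC)c(OCOC)c1C/C=C(\C)CCC=C(C)C)CC2=O | intermediate
14 | (2S)-2-{2-[(2E)-3,7-dimethylocta-2,6-dien-1-yl]-4-methoxy-3-(methoxymethoxy)phenyl}-7-methoxy-5-(methoxymethoxy)-2,3-dihydro-4H-chromen-4-one | COc1cc(OCOC)c2c(c1)O[C@H](c1ccc(OC)c(OCOC)c1C/C=C(\C)CCC=C(C)C)CC2=O | intermediate
15 | (2S)-2-{2-[(2E)-3,7-dimethylocta-2,6-dien-1-yl]-3-hydroxy-4-methoxyphenyl}-5-hydroxy-7-methoxy-2,3-dihydro-4H-chromen-4-one (CNP0130331.1) | COc1cc(O)c2c(c1)O[C@H](c1ccc(OC)c(O)c1C/C=C(\C)CCC=C(C)C)CC2=O | target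

## Step count and risk

Total steps: 9 (steps 1–4 build aldehyde 8, step 5 builds ketone 10, steps 6–9 are the common trunk).
Longest linear sequence: 8 steps (1 to 15 through steps 1, 2, 3, 4, 6, 7, 8, 9).

The three steps most likely to fail:

Step 3 (geranylation of a doubly ortho-substituted aryl metal). The risks are attack at the tertiary allylic terminus, giving the linalyl isomer, and Wurtz-type side reactions. The fallback sets out from 3 and comes back at 7. The aryllithium 5 is generated as before and transmetalated with ZnCl2 (THF, −78 to 0 °C) to chlorido[6-(1,3-dioxolan-2-yl)-3-methoxy-2-(methoxymethoxy)phenyl]zinc F1. This is cross-coupled with 4 under Pd(PPh3)4 (3 mol%, THF, rt). The Negishi coupling runs through a π-allylpalladium intermediate that is arylated at its less hindered terminus with the (E) geometry kept, and gives 7.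

Step 8 (kinetic resolution). The peri 5-OMOM group and the bulky 2-aryl group may slow the transfer hydrogenation or lower the selectivity factor, so that 14 is recovered with insufficient ee. The fallback sets out from 13 and comes back at 14. Racemic 13 is resolved physically by preparative chiral SFC on an amylose tris(3,5-dimethylphenylcarbamate) phase (CO2/MeOH), which makes no new compound (F0). The 2S enantiomer 14 is identified by its CD spectrum (positive band near 330 nm, negative band near 290 nm).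

Step 9 (acidic removal of two MOM groups next to a geranyl chain). The freed 3'-OH sits ortho to the geranyl group, so Brønsted acid may cyclise it to a chroman or hydrate the terminal alkene. The fallback sets out from 14 and comes back at 15. TMSOTf/2,2'-bipyridyl (CH2Cl2, 0 °C to rt) converts both aryl MOM ethers into (2S)-2-{2-[(2E)-3,7-dimethylocta-2,6-dien-1-yl]-4-methoxy-3-[(trimethylsilyl)oxy]phenyl}-7-methoxy-5-[(trimethylsilyl)oxy]-2,3-dihydro-4H-chromen-4-one F2. Adding water at rt hydrolyses the silyl ethers to 15 under essentially neutral conditions.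

## Further compounds

F1 | step 3 | chlorido[6-(1,3-dioxolan-2-yl)-3-methoxy-2-(methoxymethoxy)phenyl]zinc | Cl[Zn]c1c(C2OCCO2)ccc(OC)c1OCOC
F0 | step 8 | none | none
F2 | step 9 | (2S)-2-{2-[(2E)-3,7-dimethylocta-2,6-dien-1-yl]-4-methoxy-3-[(trimethylsilyl)oxy]phenyl}-7-methoxy-5-[(trimethylsilyl)oxy]-2,3-dihydro-4H-chromen-4-one | COc1cc(O[Si](C)(C)C)c2c(c1)O[C@H](c1ccc(OC)c(O[Si](C)(C)C)c1C/C=C(\C)CCC=C(C)C)CC2=O
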